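The target is an acyclic succinate half-ester, so the route rests on cutting the C2–C3 bond between the two carboxyl-bearing carbons. C2 (carrying the 4-hydroxyphenyl ring and the future CO2Me, C1) is used as an auxiliary-bound enolate carbon. C3 (carrying the benzylic CH2 of the prenylated phenol ring and the future CO2H, C4) is used as the carbinol carbon of a tyrosine-derived lactate. One SN2 alkylation forms this bond and both stereocentres without closing a ring, and leaves C1 (imide) and C4 (silylethyl ester) differentiated. Its precursors are an (S)-4-benzyloxazolidinone arylacetyl imide and an (S)-alpha-triflyloxy 2-(trimethylsilyl)ethyl ester, both phenols masked as triisopropylsilyl ethers.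

Key step: step 8

Remark on locants: C1 is the carboxyl carbon that ends as the methyl ester, C2 carries the 4-hydroxyphenyl group, C3 carries the benzyl group, and C4 is the carboxyl carbon that ends as the free acid.

Remark on protecting groups (assumption): both phenols are carried as triisopropylsilyl ethers. These allow phenol-selective silylation beside the secondary alcohol and should tolerate the hydroperoxide step. Acid-labile groups are avoided because an ortho-prenyl phenol cyclises to a chroman under acid.

Remark on reagents (assumption): 2-(trimethylsilyl)ethyl 2,2,2-trichloroacetimidate and stannane 7 are taken as purchasable.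

Step 1
Reactants: 1 3-iodo-L-tyrosine
Product: 4 (S)-2-hydroxy-3-(4-hydroxy-3-iodophenyl)propanoic acid, via diazonium carboxylate 2 (not isolated), via alpha-lactone 3 (not isolated)
Conditions: NaNO2 (slow addition), 1 M H2SO4, 1,4-dioxane, 0 °C → rt
Reagents that add atoms: water, O
Why: Diazotisation of an alpha-amino acid (van Slyke-type deamination): the carboxylate displaces N2 with inversion to alpha-lactone 3 and water opens it with a second inversion, so the (S) centre is retained overall.

Step 2
Reactants: 4 (S)-2-hydroxy-3-(4-hydroxy-3-iodophenyl)propanoic acid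
Product: 5 2-(trimethylsilyl)ethyl (S)-2-hydroxy-3-(4-hydroxy-3-iodophenyl)propanoate
Conditions: Me3SiCH2CH2OC(=NH)CCl3 (1.5 equiv), toluene/THF, 90 °C
Reagents that add atoms: 2-(trimethylsilyl)ethyl 2,2,2-trichloroacetimidate, C[Si](C)(C)CCOC(=N)C(Cl)(Cl)Cl
Why: Promoter-free trichloroacetimidate esterification: only the carboxylic acid is acidic enough to activate the imidate, so the phenol and the secondary alcohol should stay free and the stereocentre is not involved.

Step 3
Reactants: 5 2-(trimethylsilyl)ethyl (S)-2-hydroxy-3-(4-hydroxy-3-iodophenyl)propanoate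
Product: 6 2-(trimethylsilyl)ethyl (S)-2-hydroxy-3-[3-iodo-4-(triisopropylsilyloxy)phenyl]propanoate
Conditions: iPr3SiCl (1.1 equiv), imidazole, DMF, 0 °C → rt
Reagents that add atoms: chlorotriisopropylsilane, CC(C)[Si](Cl)(C(C)C)C(C)C
Why: Chemoselective O-silylation: the bulky silyl chloride should react with the acidic phenol far faster than with the hindered secondary alpha-hydroxy ester, which must stay free for step 5.

Step 4
Reactants: 6 2-(trimethylsilyl)ethyl (S)-2-hydroxy-3-[3-iodo-4-(triisopropylsilyloxy)phenyl]propanoate; 7 tributyl(3-methylbut-2-enyl)stannane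
Product: 8 2-(trimethylsilyl)ethyl (S)-2-hydroxy-3-[3-(3-methylbut-2-enyl)-4-(triisopropylsilyloxy)phenyl]propanoate
Conditions: 7 (1.3 equiv), Pd(PPh3)4 (5 mol %), degassed DMF, 90 °C
Reagents that add atoms: none
Why: Stille coupling: oxidative addition of the aryl iodide to zerovalent palladium, prenyl transfer from tin and reductive elimination at the less hindered allyl terminus should give the linear prenyl arene under neutral conditions that spare the alcohol, both silicon groups and the stereocentre.

Step 5
Reactants: 8 2-(trimethylsilyl)ethyl (S)-2-hydroxy-3-[3-(3-methylbut-2-enyl)-4-(triisopropylsilyloxy)phenyl]propanoate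
Product: 9 2-(trimethylsilyl)ethyl (S)-3-[3-(3-methylbut-2-enyl)-4-(triisopropylsilyloxy)phenyl]-2-(trifluoromethylsulfonyloxy)propanoate
Conditions: (CF3SO2)2O (1.2 equiv), 2,6-lutidine (1.5 equiv), CH2Cl2, –78 °C; cold filtration through silica, used at once
Reagents that add atoms: trifluoromethanesulfonic anhydride, O=S(=O)(OS(=O)(=O)C(F)(F)F)C(F)(F)F
Why: O-Sulfonylation of the alpha-hydroxy ester with a hindered base at low temperature takes place at oxygen only, so the (S) configuration is kept and elimination is avoided.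

Step 6
Reactants: 10 4-hydroxyphenylacetic acid
Product: 12 2-[4-(triisopropylsilyloxy)phenyl]acetic acid, via bis-silyl compound 11 (not isolated)
Conditions: iPr3SiCl (2.3 equiv), imidazole, DMF, rt; then K2CO3, THF/H2O, rt; 1 M HCl to pH 3
Reagents that add atoms: chlorotriisopropylsilane, CC(C)[Si](Cl)(C(C)C)C(C)C
Why: Exhaustive silylation followed by selective hydrolysis of the labile silyl ester, since an aryl triisopropylsilyl ether survives brief aqueous carbonate whereas the silyl ester does not.

Step 7
Reactants: 12 2-[4-(triisopropylsilyloxy)phenyl]acetic acid; 13 (S)-4-benzyl-2-oxazolidinone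
Product: 15 (S)-4-benzyl-3-{2-[4-(triisopropylsilyloxy)phenyl]acetyl}oxazolidin-2-one, via mixed pivalic anhydride 14 (not isolated)
Conditions: t-BuCOCl, Et3N, THF, –20 °C; then 13, LiCl, –20 °C → rt
Reagents that add atoms: none
Why: N-Acylation of the oxazolidinone through a mixed pivalic anhydride (LiCl/Et3N method), in which the nitrogen attacks the less hindered arylacetyl carbonyl.

Step 8
Reactants: 15 (S)-4-benzyl-3-{2-[4-(triisopropylsilyloxy)phenyl]acetyl}oxazolidin-2-one; 9 2-(trimethylsilyl)ethyl (S)-3-[3-(3-methylbut-2-enyl)-4-(triisopropylsilyloxy)phenyl]-2-(trifluoromethylsulfonyloxy)propanoate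
Product: 17 (2S,3S)-succinate with C1 as the N-acyl (S)-4-benzyloxazolidin-2-one; C2 bearing 4-(triisopropylsilyloxy)phenyl; C3 bearing 3-(3-methylbut-2-enyl)-4-(triisopropylsilyloxy)benzyl; C4 as the 2-(trimethylsilyl)ethyl ester, via sodium Z-enolate 16 (not isolated)
Conditions: 15 (1.2 equiv), NaN(SiMe3)2 (1.15 equiv), THF, –78 °C; then 9 (1.0 equiv), –78 → –40 °C; AcOH quench
Reagents that add atoms: none
Why: NaN(SiMe3)2 should give the chelated Z-enolate 16, with sodium bridging the enolate oxygen and the ring carbonyl, and its alpha-carbon attacks the triflate-bearing carbon of 9 from the side opposite the leaving group (SN2). The reaction type is the known alkylation of chiral imide enolates with alpha-triflyloxy esters to give 2,3-disubstituted succinates, and no ring is closed. C3 is set by inversion: the (S)-triflate becomes 3S because the incoming C2 ranks below the ester carbon, where the departing oxygen ranked above it. C2 is set by the 4-benzyl group of the (S)-auxiliary, which blocks one face of the chelated enolate, and the descriptor is 2S because the aryl group outranks C3. The step needs substitution to beat E2 loss of triflate to the cinnamate, and it needs face control at C2: the first is secured by the weakly basic aryl-stabilised enolate, the absence of free amide base (15 in slight excess) and the low temperature, the second by the rigid chelate. The C2–H of the product should not be removed by remaining enolate because A(1,3) strain holds it in the imide plane.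

Step 9
Reactants: 17 (2S,3S)-succinate C1 imide C4 2-(trimethylsilyl)ethyl ester
Product: 19 (2S,3S)-2-[4-(triisopropylsilyloxy)phenyl]-3-[3-(3-methylbut-2-enyl)-4-(triisopropylsilyloxy)benzyl]succinic acid 4-[2-(trimethylsilyl)ethyl] ester (C1 free acid), via peroxy acid 18 (not isolated)
Conditions: LiOH, 30% H2O2, THF/H2O, 0 °C; then aq Na2SO3; 1 M HCl to pH 3 at 0 °C
Reagents that add atoms: hydrogen peroxide, OO
Why: Hydroperoxide cleavage of an acyl oxazolidinone: the alpha-effect nucleophile HOO– attacks the exocyclic carbonyl and is only weakly basic, so C2, the silylethyl ester and the aryl silyl ethers should survive, and sulfite reduces peroxy acid 18 before acidification.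

Step 10
Reactants: 19 C1 acid C4 2-(trimethylsilyl)ethyl ester
Product: 20 1-methyl 4-[2-(trimethylsilyl)ethyl] (2S,3S)-2-[4-(triisopropylsilyloxy)phenyl]-3-[3-(3-methylbut-2-enyl)-4-(triisopropylsilyloxy)benzyl]succinate
Conditions: Me3SiCHN2, toluene/MeOH (4:1), 0 °C → rt
Reagents that add atoms: trimethylsilyldiazomethane, C[Si](C)(C)C=[N+]=[N-]
Why: O-Methylation of the carboxylic acid with trimethylsilyldiazomethane in the presence of methanol is non-basic, so the acidic benzylic C2–H is not disturbed.

Step 11
Reactants: 20 1-methyl 4-[2-(trimethylsilyl)ethyl] (2S,3S)-succinate bis(triisopropylsilyl ether)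
Product: 21 Asperteretal G2, the (2S,3S)-succinic acid 1-methyl ester with 4-hydroxyphenyl at C2 and 4-hydroxy-3-(3-methylbut-2-enyl)benzyl at C3
Conditions: Bu4NF (6 equiv), AcOH (3 equiv), THF, 0 °C → rt; pH 3 phosphate buffer work-up
Reagents that add atoms: none
Why: Fluoride-induced desilylation: the aryl silyl ethers are cleaved first and the silylethyl ester then fragments to ethene and Me3SiF, while the acetic acid buffer and the early release of the electron-rich phenol on the C2 ring should suppress epimerisation at C2.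

Compound list
1 | 3-iodo-L-tyrosine, (S)-2-amino-3-(4-hydroxy-3-iodophenyl)propanoic acid | N[C@@H](Cc1ccc(O)c(I)c1)C(=O)O | starting material
2 | (S)-1-carboxylato-2-(4-hydroxy-3-iodophenyl)ethanediazonium (diazonium carboxylate) | N#[N+][C@@H](Cc1ccc(O)c(I)c1)C(=O)[O-] | intermediate
3 | (R)-3-(4-hydroxy-3-iodobenzyl)oxiran-2-one (alpha-lactone) | O1[C@H](Cc2ccc(O)c(I)c2)C1=O | intermediate
4 | (S)-2-hydroxy-3-(4-hydroxy-3-iodophenyl)propanoic acid | O[C@@H](Cc1ccc(O)c(I)c1)C(=O)O | intermediate
5 | 2-(trimethylsilyl)ethyl (S)-2-hydroxy-3-(4-hydroxy-3-iodophenyl)propanoate | O[C@@H](Cc1ccc(O)c(I)c1)C(=O)OCC[Si](C)(C)C | intermediate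
6 | 2-(trimethylsilyl)ethyl (S)-2-hydroxy-3-[3-iodo-4-(triisopropylsilyloxy)phenyl]propanoate | O[C@@H](Cc1ccc(O[Si](C(C)C)(C(C)C)C(C)C)c(I)c1)C(=O)OCC[Si](C)(C)C | intermediate
7 | tributyl(3-methylbut-2-enyl)stannane | CC(C)=CC[Sn](CCCC)(CCCC)CCCC | starting material
8 | 2-(trimethylsilyl)ethyl (S)-2-hydroxy-3-[3-(3-methylbut-2-enyl)-4-(triisopropylsilyloxy)phenyl]propanoate | O[C@@H](Cc1ccc(O[Si](C(C)C)(C(C)C)C(C)C)c(CC=C(C)C)c1)C(=O)OCC[Si](C)(C)C | intermediate
9 | 2-(trimethylsilyl)ethyl (S)-3-[3-(3-methylbut-2-enyl)-4-(triisopropylsilyloxy)phenyl]-2-(trifluoromethylsulfonyloxy)propanoate | FC(F)(F)S(=O)(=O)O[C@@H](Cc1ccc(O[Si](C(C)C)(C(C)C)C(C)C)c(CC=C(C)C)c1)C(=O)OCC[Si](C)(C)C | intermediate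
10 | 4-hydroxyphenylacetic acid | OC(=O)Cc1ccc(O)cc1 | starting material
11 | triisopropylsilyl 2-[4-(triisopropylsilyloxy)phenyl]acetate | CC(C)[Si](C(C)C)(C(C)C)OC(=O)Cc1ccc(O[Si](C(C)C)(C(C)C)C(C)C)cc1 | intermediate
12 | 2-[4-(triisopropylsilyloxy)phenyl]acetic acid | OC(=O)Cc1ccc(O[Si](C(C)C)(C(C)C)C(C)C)cc1 | intermediate
13 | (S)-4-benzyl-2-oxazolidinone | O=C1OC[C@H](Cc2ccccc2)N1 | starting material
14 | 2-[4-(triisopropylsilyloxy)phenyl]acetic pivalic anhydride | CC(C)(C)C(=O)OC(=O)Cc1ccc(O[Si](C(C)C)(C(C)C)C(C)C)cc1 | intermediate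
15 | (S)-4-benzyl-3-{2-[4-(triisopropylsilyloxy)phenyl]acetyl}oxazolidin-2-one | O=C1OC[C@H](Cc2ccccc2)N1C(=O)Cc3ccc(O[Si](C(C)C)(C(C)C)C(C)C)cc3 | intermediate
16 | sodium Z-enolate of 15 | [Na+].O=C1OC[C@H](Cc2ccccc2)N1/C([O-])=C/c3ccc(O[Si](C(C)C)(C(C)C)C(C)C)cc3 | intermediate
17 | (2S,3S)-succinate: C1 N-acyl (S)-4-benzyloxazolidin-2-one, C2 4-(triisopropylsilyloxy)phenyl, C3 3-(3-methylbut-2-enyl)-4-(triisopropylsilyloxy)benzyl, C4 2-(trimethylsilyl)ethyl ester | O=C1OC[C@H](Cc2ccccc2)N1C(=O)[C@H](c3ccc(O[Si](C(C)C)(C(C)C)C(C)C)cc3)[C@H](Cc4ccc(O[Si](C(C)C)(C(C)C)C(C)C)c(CC=C(C)C)c4)C(=O)OCC[Si](C)(C)C | intermediate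
18 | (2S,3S)-peroxy acid at C1, otherwise as 19 | OOC(=O)[C@H](c1ccc(O[Si](C(C)C)(C(C)C)C(C)C)cc1)[C@H](Cc1ccc(O[Si](C(C)C)(C(C)C)C(C)C)c(CC=C(C)C)c1)C(=O)OCC[Si](C)(C)C | intermediate
19 | (2S,3S)-2-[4-(triisopropylsilyloxy)phenyl]-3-[3-(3-methylbut-2-enyl)-4-(triisopropylsilyloxy)benzyl]succinic acid 4-[2-(trimethylsilyl)ethyl] ester | OC(=O)[C@H](c1ccc(O[Si](C(C)C)(C(C)C)C(C)C)cc1)[C@H](Cc1ccc(O[Si](C(C)C)(C(C)C)C(C)C)c(CC=C(C)C)c1)C(=O)OCC[Si](C)(C)C | intermediate
20 | 1-methyl 4-[2-(trimethylsilyl)ethyl] (2S,3S)-2-[4-(triisopropylsilyloxy)phenyl]-3-[3-(3-methylbut-2-enyl)-4-(triisopropylsilyloxy)benzyl]succinate | COC(=O)[C@H](c1ccc(O[Si](C(C)C)(C(C)C)C(C)C)cc1)[C@H](Cc1ccc(O[Si](C(C)C)(C(C)C)C(C)C)c(CC=C(C)C)c1)C(=O)OCC[Si](C)(C)C | intermediate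
21 | Asperteretal G2, (2S,3S)-2-(4-hydroxyphenyl)-3-[4-hydroxy-3-(3-methylbut-2-enyl)benzyl]succinic acid 1-methyl ester | COC(=O)[C@H](c1ccc(O)cc1)[C@H](Cc1ccc(O)c(CC=C(C)C)c1)C(=O)O | target

Total step count: 11. Longest linear sequence: 9 steps (steps 1–5, then 8–11).

Steps most likely to fail

Step 8 (key alkylation). The chelated, alpha-aryl imide enolate is hindered and may substitute slowly. On warming, E2 loss of triflate or erosion of face control could then compete. The fallback gives up auxiliary control and sets only C3 by SN2 inversion, using a small unchelated ester enolate that already carries the C1 methyl ester. It sets out from acid 12 and triflate 9. Acid 12 is methylated with Me3SiCHN2 in toluene/MeOH to methyl 2-[4-(triisopropylsilyloxy)phenyl]acetate F1. LiN(SiMe3)2 in THF at –78 °C converts it into the lithium enolate of F1 F2, which should displace the triflate of 9 at –78 °C with inversion. This should give diester 20 together with its C2 epimer, the (2R,3S)-diester F3. The two are separated by chromatography, and F3 is recycled by equilibration at C2, the only acidic stereocentre, with catalytic DBU in toluene. The fallback comes back to the route at 20 and makes steps 9 and 10 unnecessary.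

Step 4 (Stille prenylation). Allylic transposition at palladium may lead to coupling at the tertiary allyl terminus, or oxidative addition next to the bulky silyloxy group may be slow enough for protodeiodination to compete. The fallback installs the side chain in two stages whose regiochemistry is unambiguous. It sets out from iodide 6. Stille coupling with allyltributylstannane (Pd(PPh3)4, toluene, 100 °C) should give 2-(trimethylsilyl)ethyl (S)-3-[3-allyl-4-(triisopropylsilyloxy)phenyl]-2-hydroxypropanoate F4. Olefin cross-metathesis with excess 2-methyl-2-butene (second-generation Grubbs catalyst, RuCl2(H2IMes)(PCy3)(=CHPh), CH2Cl2, 40 °C) then exchanges the terminal CH2 for an isopropylidene unit. The fallback comes back to the route at 8.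

Step 9 (auxiliary removal). Attack at the ring carbonyl of the congested imide would open the auxiliary instead of releasing it. Slow cleavage could also let hydroxide hydrolyse the silylethyl ester or enolise C2. The fallback replaces hydrolysis by thiolate transacylation and sets out from 17. LiSEt (from EtSH and n-BuLi, THF, 0 °C) should give the (2S,3S)-S-ethyl thioester at C1 F5 and free auxiliary 13. Thiophilic activation with AgOCOCF3 in MeOH buffered with 2,6-lutidine at rt should then give the methyl ester under non-basic conditions. The fallback comes back to the route at 20 and bypasses acid 19.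

Further compounds
F1 | step 8 | methyl 2-[4-(triisopropylsilyloxy)phenyl]acetate | COC(=O)Cc1ccc(O[Si](C(C)C)(C(C)C)C(C)C)cc1
F2 | step 8 | lithium enolate of F1 | [Li+].[O-]C(OC)=Cc1ccc(O[Si](C(C)C)(C(C)C)C(C)C)cc1
F3 | step 8 | 1-methyl 4-[2-(trimethylsilyl)ethyl] (2R,3S)-2-[4-(triisopropylsilyloxy)phenyl]-3-[3-(3-methylbut-2-enyl)-4-(triisopropylsilyloxy)benzyl]succinate | COC(=O)[C@@H](c1ccc(O[Si](C(C)C)(C(C)C)C(C)C)cc1)[C@H](Cc1ccc(O[Si](C(C)C)(C(C)C)C(C)C)c(CC=C(C)C)c1)C(=O)OCC[Si](C)(C)C
F4 | step 4 | 2-(trimethylsilyl)ethyl (S)-3-[3-allyl-4-(triisopropylsilyloxy)phenyl]-2-hydroxypropanoate | O[C@@H](Cc1ccc(O[Si](C(C)C)(C(C)C)C(C)C)c(CC=C)c1)C(=O)OCC[Si](C)(C)C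
F5 | step 9 | (2S,3S)-succinate with C1 as the S-ethyl thioester and C4 as the 2-(trimethylsilyl)ethyl ester, aryl groups as in 17 | CCSC(=O)[C@H](c1ccc(O[Si](C(C)C)(C(C)C)C(C)C)cc1)[C@H](Cc1ccc(O[Si](C(C)C)(C(C)C)C(C)C)c(CC=C(C)C)c1)C(=O)OCC[Si](C)(C)C
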